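**Strategy.** The methoxy-para-quinone (ring B) is built last by a Dötz benzannulation rather than carried through the route. An enantiopure 2-ethynylchromanone, a methoxy(1-methoxyvinyl)carbene complex of chromium and one of its CO ligands assemble to a chromium-bound dienylketene. Its 6π-electrocyclisation closes ring B by joining the CO-derived carbonyl carbon (the quinone C=O flanking the chromanyl-bearing carbon) to the vinyl CH2 terminus (the ring CH next to C–OMe). This exploits the para-dioxygenated six-membered ring with its two ring CH atoms and its single C–C link to C2 of the chromanone; (NH4)2Ce(NO3)6 work-up delivers the quinone. C2 is set earlier by copper-catalysed asymmetric alkynylation of a chromone.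

Key step: step 7

Remark (assumption): the single stereocentre, C2 of the chromanone, is S. The bis(oxazoline) ligand of step 4 is assumed to be the enantiomer that delivers this sense of induction; both antipodes are commercial.

**Step 1**
Reactants: 1 2',4',6'-trihydroxyacetophenone
Product: 2 2',4',6'-trihydroxy-3',5'-dimethylacetophenone
Conditions: MeI (2.1 equiv), NaOMe, MeOH, 0 °C to reflux
Reagents that add atoms: methyl iodide, CI
Why: Double C-alkylation of the phloroglucinol-type phenoxide (reacting through its vinylogous enolate carbons) at the two free ring positions, a known C-methylation of phloroacetophenone; limiting MeI to two equivalents should restrain geminal over-alkylation.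

**Step 2**
Reactants: 2 2',4',6'-trihydroxy-3',5'-dimethylacetophenone
Product: 3 2',6'-dihydroxy-4'-methoxy-3',5'-dimethylacetophenone
Conditions: Me2SO4 (1.0 equiv), K2CO3 (1.1 equiv), acetone, rt
Reagents that add atoms: dimethyl sulfate, COS(=O)(=O)OC
Why: Williamson etherification in which the 4'-OH, para to the acetyl group and not hydrogen-bonded to it, should ionise and react first, while the two ortho hydroxyls are deactivated by chelation to and crowding by the acetyl group.

**Step 3**
Reactants: 3 2',6'-dihydroxy-4'-methoxy-3',5'-dimethylacetophenone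
Product: 5 5-hydroxy-7-methoxy-6,8-dimethyl-4H-chromen-4-one, via enaminone 4 (not isolated)
Conditions: Me2NCH(OMe)2, toluene, 90 °C; then conc. HCl, CH2Cl2, 40 °C
Reagents that add atoms: N,N-dimethylformamide dimethyl acetal, COC(OC)N(C)C
Why: Enaminone formation at the acetyl CH3 followed by acid-mediated addition–elimination of an ortho-OH with loss of Me2NH is the standard enaminone route to 2,3-unsubstituted chromones; the two ortho hydroxyls are equivalent by symmetry, so only one chromone can form.

**Step 4**
Reactants: 5 5-hydroxy-7-methoxy-6,8-dimethyl-4H-chromen-4-one; 6 trimethylsilylacetylene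
Product: 9 (S)-5-(tert-butyldimethylsilyloxy)-7-methoxy-6,8-dimethyl-2-[(trimethylsilyl)ethynyl]chroman-4-one, via benzopyrylium triflate 7 (not isolated), via silyl enol ether 8 (not isolated)
Conditions: TBSOTf (2.3 equiv), 2,6-lutidine (1.05 equiv), ClCH2CH2Cl, 0 to 60 °C; then CuI (10 mol%), 2,2'-isopropylidenebis(4-phenyl-2-oxazoline) (12 mol%; ligand antipode chosen for 2S), 6, iPr2NEt, toluene, −78 to −40 °C; then 1 M HCl, THF, 0 °C
Reagents that add atoms: tert-butyldimethylsilyl triflate, CC(C)(C)[Si](C)(C)OS(=O)(=O)C(F)(F)F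
Why: Silylation of the 5-OH and of the C4 carbonyl oxygen should give the aromatic 4-silyloxybenzopyrylium ion 7, to which the chiral bis(oxazoline)–copper acetylide adds at C2 (catalytic enantioselective alkynylation of chromone-derived oxocarbenium ions); the ligand shields one face of the planar cation and so sets the 2S centre, and the mild acid hydrolyses only the silyl enol ether of 8.

**Step 5**
Reactants: 9 (S)-5-(tert-butyldimethylsilyloxy)-7-methoxy-6,8-dimethyl-2-[(trimethylsilyl)ethynyl]chroman-4-one
Product: 10 (S)-2-ethynyl-5-hydroxy-7-methoxy-6,8-dimethylchroman-4-one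
Conditions: Bu4NF (2.5 equiv), AcOH (2.5 equiv), THF, 0 °C
Reagents that add atoms: none
Why: Fluoride-induced desilylation should cleave both the aryl O–Si and the alkynyl C–Si bond, and the AcOH buffer keeps the medium non-basic so that C2 cannot epimerise by E1cB ring opening (retro-oxa-Michael).

**Step 6**
Reactants: 11 methyl vinyl ether; 12 Cr(CO)6
Product: 15 pentacarbonyl[methoxy(1-methoxyethenyl)carbene]chromium, via 1-methoxyvinyllithium 13 (not isolated), via lithium acylchromate 14 (not isolated)
Conditions: t-BuLi, THF, −78 to 0 °C; then Cr(CO)6, THF, 0 °C to rt; then Me3OBF4, CH2Cl2, 0 °C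
Reagents that add atoms: trimethyloxonium tetrafluoroborate, C[O+](C)C.F[B-](F)(F)F
Why: Fischer carbene synthesis, in which the α-lithiated enol ether adds to a CO ligand of zerovalent chromium and the resulting acylchromate is O-methylated by the Meerwein salt; α-oxygenated alkenyl carbene complexes made this way from lithiated cyclic enol ethers are isolable, which supports the acyclic case.

**Step 7**
Reactants: 10 (S)-2-ethynyl-5-hydroxy-7-methoxy-6,8-dimethylchroman-4-one; 15 pentacarbonyl[methoxy(1-methoxyethenyl)carbene]chromium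
Product: 18 (S)-2-(5-hydroxy-7-methoxy-6,8-dimethyl-4-oxochroman-2-yl)-5-methoxy-1,4-benzoquinone, via dienylketene chromium complex 16 (not isolated), via dimethoxyphenol chromium complex 17 (not isolated)
Conditions: 15 (1.5 equiv), THF, 50 °C, Ar; then (NH4)2Ce(NO3)6, MeCN/H2O, 0 °C
Reagents that add atoms: water, O
Why: Dötz benzannulation: loss of one CO from 15, insertion of the terminal alkyne into Cr=C (alkyne CH to the carbene carbon) and CO insertion should give the η4-dienylketene 16, whose thermal disrotatory 6π-electrocyclisation closes the six-membered ring B by joining the CO-derived acyl carbon to the CH2 terminus of the methoxyvinyl group, and enolisation gives arene complex 17. The closest known reaction type is the benzannulation of alkenyl(methoxy)carbene chromium complexes, α-oxygenated (2-oxacycloalkenyl) ones included, with terminal alkynes followed by oxidative work-up to the quinone. (NH4)2Ce(NO3)6 then removes the Cr(CO)3 unit and oxidises the 4-methoxyphenol to the para-quinone, water attacking the carbon that carried the carbene methoxy group, which leaves as methanol. No new stereocentre is formed, and C2 of the chromanone should be untouched by the neutral thermal conditions and the short, cold oxidation. Regioselectivity (chromanyl next to the CO-derived carbon) is secured by the steric bias of a terminal alkyne, and phenol formation over cyclobutenone or furan formation by the use of an alkenyl carbene in THF. Chemoselective oxidation is expected because ring B is a far more electron-rich para-methoxyphenol than the acyl-deactivated, chelated, fully substituted ring A, and a para-quinone retaining the vinylogous-ester methoxy group is the normal outcome for 4,5-dimethoxyphenols.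

**Compound list**

1 | 2',4',6'-trihydroxyacetophenone | CC(=O)c1c(O)cc(O)cc1O | starting material
2 | 2',4',6'-trihydroxy-3',5'-dimethylacetophenone | CC(=O)c1c(O)c(C)c(O)c(C)c1O | intermediate
3 | 2',6'-dihydroxy-4'-methoxy-3',5'-dimethylacetophenone | CC(=O)c1c(O)c(C)c(OC)c(C)c1O | intermediate
4 | (E)-1-(2,6-dihydroxy-4-methoxy-3,5-dimethylphenyl)-3-(dimethylamino)prop-2-en-1-one (enaminone, formed in the flask) | CN(C)/C=C/C(=O)c1c(O)c(C)c(OC)c(C)c1O | intermediate
5 | 5-hydroxy-7-methoxy-6,8-dimethyl-4H-chromen-4-one | O=c1ccoc2c(C)c(OC)c(C)c(O)c12 | intermediate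
6 | trimethylsilylacetylene | C#C[Si](C)(C)C | starting material
7 | 4,5-bis(tert-butyldimethylsilyloxy)-7-methoxy-6,8-dimethylchromenylium triflate (formed in the flask) | CC(C)(C)[Si](C)(C)Oc1cc[o+]c2c(C)c(OC)c(C)c(O[Si](C)(C)C(C)(C)C)c12.[O-]S(=O)(=O)C(F)(F)F | intermediate
8 | (S)-4,5-bis(tert-butyldimethylsilyloxy)-7-methoxy-6,8-dimethyl-2-[(trimethylsilyl)ethynyl]-2H-chromene (formed in the flask) | C[Si](C)(C)C#C[C@@H]1C=C(O[Si](C)(C)C(C)(C)C)c2c(O[Si](C)(C)C(C)(C)C)c(C)c(OC)c(C)c2O1 | intermediate
9 | (S)-5-(tert-butyldimethylsilyloxy)-7-methoxy-6,8-dimethyl-2-[(trimethylsilyl)ethynyl]chroman-4-one | C[Si](C)(C)C#C[C@@H]1CC(=O)c2c(O[Si](C)(C)C(C)(C)C)c(C)c(OC)c(C)c2O1 | intermediate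
10 | (S)-2-ethynyl-5-hydroxy-7-methoxy-6,8-dimethylchroman-4-one | C#C[C@@H]1CC(=O)c2c(O)c(C)c(OC)c(C)c2O1 | intermediate
11 | methyl vinyl ether | COC=C | starting material
12 | Cr(CO)6, hexacarbonylchromium | [Cr].[C-]#[O+].[C-]#[O+].[C-]#[O+].[C-]#[O+].[C-]#[O+].[C-]#[O+] | starting material
13 | 1-methoxyvinyllithium (formed in the flask) | [Li]C(OC)=C | intermediate
14 | lithium pentacarbonyl(2-methoxyacryloyl)chromate (formed in the flask) | [Li+].[O-]C(=[Cr])C(OC)=C.[C-]#[O+].[C-]#[O+].[C-]#[O+].[C-]#[O+].[C-]#[O+] | intermediate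
15 | pentacarbonyl[methoxy(1-methoxyethenyl)carbene]chromium | COC(=[Cr])C(OC)=C.[C-]#[O+].[C-]#[O+].[C-]#[O+].[C-]#[O+].[C-]#[O+] | intermediate
16 | Cr(CO)3 complex of (3E)-2-[(2S)-5-hydroxy-7-methoxy-6,8-dimethyl-4-oxochroman-2-yl]-4,5-dimethoxyhexa-1,3,5-trien-1-one (formed in the flask) | C=C(OC)/C(OC)=C\C(=C=O)[C@@H]1CC(=O)c2c(O)c(C)c(OC)c(C)c2O1.[Cr].[C-]#[O+].[C-]#[O+].[C-]#[O+] | intermediate
17 | Cr(CO)3 complex of (S)-5-hydroxy-2-(2-hydroxy-4,5-dimethoxyphenyl)-7-methoxy-6,8-dimethylchroman-4-one (formed in the flask) | COc1cc(O)c(cc1OC)[C@@H]1CC(=O)c2c(O)c(C)c(OC)c(C)c2O1.[Cr].[C-]#[O+].[C-]#[O+].[C-]#[O+] | intermediate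
18 | (S)-2-(5-hydroxy-7-methoxy-6,8-dimethyl-4-oxochroman-2-yl)-5-methoxy-1,4-benzoquinone (CNP0208927.1) | COC1=CC(=O)C([C@@H]2CC(=O)c3c(O)c(C)c(OC)c(C)c3O2)=CC1=O | target

**Step count.** Total: 7 steps. Longest linear sequence: 6 steps (steps 1–5 and 7); step 6 is a one-step side branch.

**Steps most likely to fail**

1. Step 7 (key step). The electron-rich carbene complex may decompose before alkyne insertion, or the vinylketene may be diverted to non-aromatic products. The electron-rich 2'-hydroxyaryl intermediate may also open at C2 by an ortho-quinone-methide pathway, and ring A may be over-oxidised in the cerium work-up. Fallback: setting out from chromone 5, an asymmetric conjugate addition of 2,4,5-trimethoxyphenylboronic acid would be run with Pd(OCOCF3)2 and 4-tert-butyl-2-(pyridin-2-yl)-2-oxazoline (the antipode that gives 2S), NH4PF6, ClCH2CH2Cl/H2O, 60 °C. It would give (S)-5-hydroxy-7-methoxy-6,8-dimethyl-2-(2,4,5-trimethoxyphenyl)chroman-4-one F1. Oxidative demethylation of the para-related 2,5-dimethoxy pair of ring B with (NH4)2Ce(NO3)6 in MeCN/H2O at 0 °C would then return to the route at target 18, bypassing steps 4–7.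

2. Step 4. Ionisation to the benzopyrylium ion may be incomplete, or facial selectivity may erode, because of the crowded peri-bis(silyloxy) array. Fallback: setting out from 2, the sequence would run as follows and rejoin the route at 10.
   - Methylation of all but the chelated hydroxyl (Me2SO4 2.2 equiv, K2CO3, acetone, reflux) would give 2'-hydroxy-4',6'-dimethoxy-3',5'-dimethylacetophenone F2.
   - The conditions of step 3 would give, through (E)-3-(dimethylamino)-1-(2-hydroxy-4,6-dimethoxy-3,5-dimethylphenyl)prop-2-en-1-one F3, 5,7-dimethoxy-6,8-dimethyl-4H-chromen-4-one F4.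
   - The alkynylation of step 4 with a single equivalent of TBSOTf and no lutidine would proceed through 4-(tert-butyldimethylsilyloxy)-5,7-dimethoxy-6,8-dimethylchromenylium triflate F5 and (S)-4-(tert-butyldimethylsilyloxy)-5,7-dimethoxy-6,8-dimethyl-2-[(trimethylsilyl)ethynyl]-2H-chromene F6 to (S)-5,7-dimethoxy-6,8-dimethyl-2-[(trimethylsilyl)ethynyl]chroman-4-one F7.
   - Chelation-directed cleavage of the peri methyl ether (BCl3, CH2Cl2, −78 °C) would give (S)-5-hydroxy-7-methoxy-6,8-dimethyl-2-[(trimethylsilyl)ethynyl]chroman-4-one F8.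
   - The conditions of step 5 would convert F8 into 10.

3. Step 2. Site selectivity may be lost (methylation of an ortho-hydroxyl or double methylation) because the 4'-OH is flanked by two methyl groups. Fallback: setting out from 2, the chromone would be closed first under the conditions of step 3, through (E)-3-(dimethylamino)-1-(2,4,6-trihydroxy-3,5-dimethylphenyl)prop-2-en-1-one F9, to 5,7-dihydroxy-6,8-dimethyl-4H-chromen-4-one F10. In F10 the 5-OH is locked by chelation to the C4 carbonyl, so MeI (1.05 equiv), K2CO3, acetone, rt should methylate only the 7-OH and return to the route at 5.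

**Further compounds**

F1 | step 7 | (S)-5-hydroxy-7-methoxy-6,8-dimethyl-2-(2,4,5-trimethoxyphenyl)chroman-4-one | COc1cc(OC)c(cc1OC)[C@@H]1CC(=O)c2c(O)c(C)c(OC)c(C)c2O1
F2 | step 4 | 2'-hydroxy-4',6'-dimethoxy-3',5'-dimethylacetophenone | CC(=O)c1c(O)c(C)c(OC)c(C)c1OC
F3 | step 4 | (E)-3-(dimethylamino)-1-(2-hydroxy-4,6-dimethoxy-3,5-dimethylphenyl)prop-2-en-1-one | CN(C)/C=C/C(=O)c1c(O)c(C)c(OC)c(C)c1OC
F4 | step 4 | 5,7-dimethoxy-6,8-dimethyl-4H-chromen-4-one | O=c1ccoc2c(C)c(OC)c(C)c(OC)c12
F5 | step 4 | 4-(tert-butyldimethylsilyloxy)-5,7-dimethoxy-6,8-dimethylchromenylium triflate | CC(C)(C)[Si](C)(C)Oc1cc[o+]c2c(C)c(OC)c(C)c(OC)c12.[O-]S(=O)(=O)C(F)(F)F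
F6 | step 4 | (S)-4-(tert-butyldimethylsilyloxy)-5,7-dimethoxy-6,8-dimethyl-2-[(trimethylsilyl)ethynyl]-2H-chromene | C[Si](C)(C)C#C[C@@H]1C=C(O[Si](C)(C)C(C)(C)C)c2c(OC)c(C)c(OC)c(C)c2O1
F7 | step 4 | (S)-5,7-dimethoxy-6,8-dimethyl-2-[(trimethylsilyl)ethynyl]chroman-4-one | C[Si](C)(C)C#C[C@@H]1CC(=O)c2c(OC)c(C)c(OC)c(C)c2O1
F8 | step 4 | (S)-5-hydroxy-7-methoxy-6,8-dimethyl-2-[(trimethylsilyl)ethynyl]chroman-4-one | C[Si](C)(C)C#C[C@@H]1CC(=O)c2c(O)c(C)c(OC)c(C)c2O1
F9 | step 2 | (E)-3-(dimethylamino)-1-(2,4,6-trihydroxy-3,5-dimethylphenyl)prop-2-en-1-one | CN(C)/C=C/C(=O)c1c(O)c(C)c(O)c(C)c1O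
F10 | step 2 | 5,7-dihydroxy-6,8-dimethyl-4H-chromen-4-one | O=c1ccoc2c(C)c(O)c(C)c(O)c12
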